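**Plan**
The retrosynthesis cuts the depside ester bond (ring B O4 to the ring A carbonyl), then the ring B bonds C1–C6 and C3–C4, and in ring A the C1–CO2H and C3–CH2OH bonds.
Ring B has methyls on C3 and C6, oxygens on C2 and C4 and the carboxyl on C1, which is the pattern of a cyclohexane-2,4-dione-1-carboxylate. A 3-oxopentanoate supplies C1–C3 with the 3-methyl and a crotonate supplies C4–C6 with the 6-methyl.
Forward: the two benzyl esters are annulated to the ring B dione, while 3,5-dimethoxytoluene is hydroxymethylated between its methoxy groups, silylated, brominated and carboxylated to the ring A acid.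
The ring A acid chloride acylates the C4 enol oxygen of the dione. Ring B is then aromatised by selenoxide elimination, which uncovers the 2-hydroxyl, and benzyl ester hydrogenolysis and desilylation finish the route.
The target has no stereocentre; those formed on the way are erased when ring B becomes aromatic.
Key step: step 3

Remark: ring B positions are numbered as in the target benzoic acid (C1 carries the carboxyl); compounds 6, 7, 15 and 16 are carried as mixtures of stereoisomers and tautomers.

**Route**

Step 1
Reactants: 1 methyl 3-oxopentanoate; 2 benzyl alcohol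
Product: 3 benzyl 3-oxopentanoate
Conditions: BnOH (1.0 equiv), DMAP (cat.), toluene, reflux, MeOH removed over 4 Å sieves
Reagents that add atoms: none
Why: Transesterification of a β-keto ester, which exchanges readily through its acylketene or DMAP adduct and is driven by removal of methanol.

Step 2
Reactants: 4 (E)-but-2-enoic acid; 2 benzyl alcohol
Product: 5 benzyl (E)-but-2-enoate
Conditions: TsOH·H2O (cat.), toluene, reflux, Dean–Stark
Reagents that add atoms: none
Why: Fischer esterification driven by azeotropic removal of water; the conjugated E alkene is the stable isomer and should not move.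

Step 3
Reactants: 3 benzyl 3-oxopentanoate; 5 benzyl (E)-but-2-enoate
Product: 7 benzyl 3,6-dimethyl-2,4-dioxocyclohexane-1-carboxylate, via Michael adduct 6 (not isolated)
Conditions: NaOBn (1.0 M in BnOH, 1.1 equiv), THF, 0 → 60 °C; then 1 M HCl, 0 °C
Reagents that add atoms: none
Why: Benzyloxide deprotonates 3 at its doubly activated C2, and this enolate adds to the β-carbon of 5 (Michael addition, ring B C1–C6 bond) to give 6 after proton transfer. Equilibrating proton transfers then expose the propanoyl CH2 enolate of 6, which attacks the crotonate-derived ester carbonyl and expels benzyloxide (Dieckmann condensation, C3–C4 bond); this closure is 6-exo-trig and is the only Claisen or aldol closure open to 6 that gives a six-membered ring. The closest known reaction is the sodium alkoxide annulation of acetoacetates or 3-oxopentanoates with crotonates to dihydro-orsellinate esters. The product is a vinylogous acid and is held as its sodium salt, which pulls the equilibria forward and is why a full equivalent of base is used. The stereocentres at C1, C3 and C6 need no control, since all are epimerisable and vanish on aromatisation. The selectivity needed is regiochemical (Michael through the central carbon, Claisen through the propanoyl CH2); it is secured by the acidity order within the keto ester and by ring size, and the matched benzyloxide and benzyl esters make ester exchange degenerate.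

Step 4
Reactants: 8 3,5-dimethoxytoluene
Product: 10 (2,6-dimethoxy-4-methylphenyl)methanol, via aldehyde 9 (not isolated)
Conditions: n-BuLi, TMEDA, THF, 0 °C → rt; DMF, 0 °C; then MeOH, NaBH4, 0 °C; aq. NH4Cl
Reagents that add atoms: N,N-dimethylformamide, CN(C)C=O
Why: Directed ortho-metalation at the position flanked by both methoxy groups, formylation of the aryllithium with DMF and borohydride reduction of the aldehyde released on adding methanol.

Step 5
Reactants: 10 (2,6-dimethoxy-4-methylphenyl)methanol
Product: 11 tert-butyl[(2,6-dimethoxy-4-methylphenyl)methoxy]dimethylsilane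
Conditions: TBSCl, imidazole, DMF, rt
Reagents that add atoms: tert-butyldimethylsilyl chloride, CC(C)(C)[Si](C)(C)Cl
Why: Standard imidazole-promoted silylation of a primary alcohol; the silyl ether masks the hydroxyl through the organolithium and acid chloride steps.

Step 6
Reactants: 11 tert-butyl[(2,6-dimethoxy-4-methylphenyl)methoxy]dimethylsilane
Product: 12 [(3-bromo-2,6-dimethoxy-4-methylphenyl)methoxy](tert-butyl)dimethylsilane
Conditions: NBS (1.0 equiv), MeCN, 0 °C → rt, dark
Reagents that add atoms: N-bromosuccinimide, O=C1CCC(=O)N1Br
Why: Electrophilic aromatic bromination of an activated arene in a polar solvent; the two free ring positions are equivalent by symmetry (each ortho and para to a methoxy group), so one regioisomer should form.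

Step 7
Reactants: 12 [(3-bromo-2,6-dimethoxy-4-methylphenyl)methoxy](tert-butyl)dimethylsilane
Product: 13 3-{[(tert-butyldimethylsilyl)oxy]methyl}-2,4-dimethoxy-6-methylbenzoic acid
Conditions: n-BuLi, THF, −78 °C; CO2 (dry gas), −78 °C → rt; 1 M HCl to pH 4, 0 °C
Reagents that add atoms: carbon dioxide, O=C=O
Why: Bromine–lithium exchange is fast at −78 °C and outruns lateral metalation of the neighbouring methyl, and carboxylation of the aryllithium fixes the carboxyl between the methyl and a methoxy group.

Step 8
Reactants: 13 3-{[(tert-butyldimethylsilyl)oxy]methyl}-2,4-dimethoxy-6-methylbenzoic acid; 7 benzyl 3,6-dimethyl-2,4-dioxocyclohexane-1-carboxylate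
Product: 15 benzyl 4-[(3-{[(tert-butyldimethylsilyl)oxy]methyl}-2,4-dimethoxy-6-methylbenzoyl)oxy]-3,6-dimethyl-2-oxocyclohex-3-ene-1-carboxylate, via acid chloride 14 (not isolated)
Conditions: 13, 1-chloro-N,N,2-trimethylprop-1-en-1-amine (1.05 equiv), CH2Cl2, 0 °C → rt; then added to 7, Et3N, CH2Cl2, 0 °C → rt
Reagents that add atoms: none
Why: O-acylation of a cyclic 1,3-dione enolate by an aroyl chloride made under neutral conditions that spare the silyl ether; the C3 methyl disfavours C-acylation, and the hindered electrophile should take the C4 oxygen, which sits next to a CH2, over the C2 oxygen, which is crowded by the C1 ester and remains part of the β-keto ester.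

Step 9
Reactants: 15 benzyl 4-[(3-{[(tert-butyldimethylsilyl)oxy]methyl}-2,4-dimethoxy-6-methylbenzoyl)oxy]-3,6-dimethyl-2-oxocyclohex-3-ene-1-carboxylate
Product: 17 benzyl 4-[(3-{[(tert-butyldimethylsilyl)oxy]methyl}-2,4-dimethoxy-6-methylbenzoyl)oxy]-2-hydroxy-3,6-dimethylbenzoate, via selenide 16 (not isolated)
Conditions: PhSeCl, pyridine, CH2Cl2, 0 °C → rt; then 30% H2O2, 0 °C → rt
Reagents that add atoms: none
Why: Reich selenenylation of the β-keto ester at C1 through its enol, oxidation to the selenoxide and syn-elimination towards the C6 hydrogen give a cyclohexa-2,5-dienone that tautomerises to the salicylate; selenium should enter anti to the C6 methyl and so cis to the hydrogen it must remove, and PhSeCl should leave the electron-rich ring A and its benzylic silyl ether untouched.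

Step 10
Reactants: 17 benzyl 4-[(3-{[(tert-butyldimethylsilyl)oxy]methyl}-2,4-dimethoxy-6-methylbenzoyl)oxy]-2-hydroxy-3,6-dimethylbenzoate
Product: 18 4-[(3-{[(tert-butyldimethylsilyl)oxy]methyl}-2,4-dimethoxy-6-methylbenzoyl)oxy]-2-hydroxy-3,6-dimethylbenzoic acid
Conditions: H2 (1 atm), 10% Pd/C, EtOAc, rt
Reagents that add atoms: none
Why: Hydrogenolysis of a benzyl ester, the usual carboxyl release in depside work; in neutral ethyl acetate it should be much faster than cleavage of the silylated benzylic C–O bond of ring A, and the hindered aryl ester is inert (selenium residues from step 9 must be removed first).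

Step 11
Reactants: 18 4-[(3-{[(tert-butyldimethylsilyl)oxy]methyl}-2,4-dimethoxy-6-methylbenzoyl)oxy]-2-hydroxy-3,6-dimethylbenzoic acid
Product: 19 2-hydroxy-4-{[3-(hydroxymethyl)-2,4-dimethoxy-6-methylbenzoyl]oxy}-3,6-dimethylbenzoic acid (CNP0372912.0)
Conditions: HF·pyridine, pyridine, THF, 0 °C → rt
Reagents that add atoms: none
Why: Fluoride-driven cleavage of a primary silyl ether under pyridine-buffered conditions that should leave the depside ester and the electron-rich benzylic alcohol intact.

**Compound list**
1 | methyl 3-oxopentanoate | CCC(=O)CC(=O)OC | starting material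
2 | benzyl alcohol | OCc1ccccc1 | starting material
3 | benzyl 3-oxopentanoate | CCC(=O)CC(=O)OCc1ccccc1 | intermediate
4 | (E)-but-2-enoic acid | C/C=C/C(=O)O | starting material
5 | benzyl (E)-but-2-enoate | C/C=C/C(=O)OCc1ccccc1 | intermediate
6 | dibenzyl 3-methyl-2-propanoylpentanedioate (Michael adduct, mixture of diastereomers, not isolated) | CCC(=O)C(C(=O)OCc1ccccc1)C(C)CC(=O)OCc1ccccc1 | intermediate
7 | benzyl 3,6-dimethyl-2,4-dioxocyclohexane-1-carboxylate (mixture of diastereomers and enol tautomers) | CC1CC(=O)C(C)C(=O)C1C(=O)OCc1ccccc1 | intermediate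
8 | 3,5-dimethoxytoluene | COc1cc(C)cc(OC)c1 | starting material
9 | 2,6-dimethoxy-4-methylbenzaldehyde (not isolated) | COc1cc(C)cc(OC)c1C=O | intermediate
10 | (2,6-dimethoxy-4-methylphenyl)methanol | COc1cc(C)cc(OC)c1CO | intermediate
11 | tert-butyl[(2,6-dimethoxy-4-methylphenyl)methoxy]dimethylsilane | COc1cc(C)cc(OC)c1CO[Si](C)(C)C(C)(C)C | intermediate
12 | [(3-bromo-2,6-dimethoxy-4-methylphenyl)methoxy](tert-butyl)dimethylsilane | COc1cc(C)c(Br)c(OC)c1CO[Si](C)(C)C(C)(C)C | intermediate
13 | 3-{[(tert-butyldimethylsilyl)oxy]methyl}-2,4-dimethoxy-6-methylbenzoic acid | COc1cc(C)c(C(=O)O)c(OC)c1CO[Si](C)(C)C(C)(C)C | intermediate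
14 | 3-{[(tert-butyldimethylsilyl)oxy]methyl}-2,4-dimethoxy-6-methylbenzoyl chloride (not isolated) | COc1cc(C)c(C(=O)Cl)c(OC)c1CO[Si](C)(C)C(C)(C)C | intermediate
15 | benzyl 4-[(3-{[(tert-butyldimethylsilyl)oxy]methyl}-2,4-dimethoxy-6-methylbenzoyl)oxy]-3,6-dimethyl-2-oxocyclohex-3-ene-1-carboxylate (mixture of diastereomers and keto–enol forms) | CC1CC(OC(=O)c2c(C)cc(OC)c(CO[Si](C)(C)C(C)(C)C)c2OC)=C(C)C(=O)C1C(=O)OCc1ccccc1 | intermediate
16 | benzyl 4-[(3-{[(tert-butyldimethylsilyl)oxy]methyl}-2,4-dimethoxy-6-methylbenzoyl)oxy]-3,6-dimethyl-2-oxo-1-(phenylselanyl)cyclohex-3-ene-1-carboxylate (not isolated; selenium expected trans to the C6 methyl) | CC1CC(OC(=O)c2c(C)cc(OC)c(CO[Si](C)(C)C(C)(C)C)c2OC)=C(C)C(=O)C1([Se]c3ccccc3)C(=O)OCc3ccccc3 | intermediate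
17 | benzyl 4-[(3-{[(tert-butyldimethylsilyl)oxy]methyl}-2,4-dimethoxy-6-methylbenzoyl)oxy]-2-hydroxy-3,6-dimethylbenzoate | Cc1cc(OC(=O)c2c(C)cc(OC)c(CO[Si](C)(C)C(C)(C)C)c2OC)c(C)c(O)c1C(=O)OCc1ccccc1 | intermediate
18 | 4-[(3-{[(tert-butyldimethylsilyl)oxy]methyl}-2,4-dimethoxy-6-methylbenzoyl)oxy]-2-hydroxy-3,6-dimethylbenzoic acid | Cc1cc(OC(=O)c2c(C)cc(OC)c(CO[Si](C)(C)C(C)(C)C)c2OC)c(C)c(O)c1C(=O)O | intermediate
19 | 2-hydroxy-4-{[3-(hydroxymethyl)-2,4-dimethoxy-6-methylbenzoyl]oxy}-3,6-dimethylbenzoic acid | COc1cc(C)c(C(=O)Oc2cc(C)c(C(=O)O)c(O)c2C)c(OC)c1CO | target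

**Count**
Total steps: 11. Longest linear sequence: 8 steps (8 to 19 through steps 4 to 11).

**Steps most likely to fail**

Step 8. The acyl group may go partly to the C2 enol oxygen or migrate between the two enol oxygens, and the doubly ortho-substituted acid chloride may react so slowly that hydrolysis of the enol ester competes. The fallback aromatises ring B before the ester bond is made. Setting out from 7, N-chlorosuccinimide in CH2Cl2 should chlorinate the dione carbon to give benzyl 3-chloro-3,6-dimethyl-2,4-dioxocyclohexane-1-carboxylate F1. Heating this with LiCl in DMF should eliminate HCl and give, after tautomerisation, benzyl 2,4-dihydroxy-3,6-dimethylbenzoate F2. Acylation of this phenol with acid chloride 14 (Et3N, cat. DMAP, CH2Cl2) should occur at the 4-hydroxyl, because the 2-hydroxyl is hydrogen-bonded to the ester and flanked on both sides. The route is rejoined at 17, and steps 8 and 9 are bypassed.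

Step 9. Selenium may be delivered to the face of C1 that leaves no syn hydrogen on C6, so that elimination stalls, or the new phenol may be oxidised further by the seleninic acid and peroxide present. The fallback replaces the selenoxide by a palladium-mediated dehydrosilylation. Setting out from 15, TMSOTf and Et3N in CH2Cl2 at 0 °C should give the silyl dienol ether benzyl 4-[(3-{[(tert-butyldimethylsilyl)oxy]methyl}-2,4-dimethoxy-6-methylbenzoyl)oxy]-3,6-dimethyl-2-[(trimethylsilyl)oxy]cyclohexa-1,3-diene-1-carboxylate F3. Saegusa–Ito oxidation with Pd(OAc)2 in MeCN should then form the C1–C6 double bond, since the palladium enolate can reach the C6 hydrogen from either face, and the dienone tautomerises to the phenol. The route is rejoined at 17.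

Step 3. Benzyloxide may attack the benzyl esters at the benzylic carbon, after which the β-keto acid decarboxylates, or the crotonate may oligomerise faster than the Michael–Dieckmann sequence proceeds. The fallback runs the annulation in the methyl ester series. Setting out from 1, reaction with commercial methyl (E)-but-2-enoate and NaOMe in refluxing MeOH should give methyl 3,6-dimethyl-2,4-dioxocyclohexane-1-carboxylate F4. Heating this β-keto ester with 2 in toluene while methanol distils should exchange the ester, and a dilute acid wash should hydrolyse any benzyl enol ether formed at O4. The route is rejoined at 7.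

**Further compounds**
F1 | step 8 | benzyl 3-chloro-3,6-dimethyl-2,4-dioxocyclohexane-1-carboxylate | CC1CC(=O)C(C)(Cl)C(=O)C1C(=O)OCc1ccccc1
F2 | step 8 | benzyl 2,4-dihydroxy-3,6-dimethylbenzoate | Cc1cc(O)c(C)c(O)c1C(=O)OCc1ccccc1
F3 | step 9 | benzyl 4-[(3-{[(tert-butyldimethylsilyl)oxy]methyl}-2,4-dimethoxy-6-methylbenzoyl)oxy]-3,6-dimethyl-2-[(trimethylsilyl)oxy]cyclohexa-1,3-diene-1-carboxylate | CC1CC(OC(=O)c2c(C)cc(OC)c(CO[Si](C)(C)C(C)(C)C)c2OC)=C(C)C(O[Si](C)(C)C)=C1C(=O)OCc1ccccc1
F4 | step 3 | methyl 3,6-dimethyl-2,4-dioxocyclohexane-1-carboxylate | CC1CC(=O)C(C)C(=O)C1C(=O)OC
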